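(The runs were computed for an exercise, noise included.)

Decide first how many nucleophiles to count for each target in this flask, which is Monday's flask followed on to later times.

| flask | electrophile | nucleophile | free base | remark | time |
|---|---|---|---|---|---|
| Monday's | 1.9 M | 2.47 M | 0.57 M | the very flask that is asked about, followed so far |  |
| flask | 1.9 M | 2.47 M | 0.570 M |  | 30 h |

Monday's run (percent of the electrophile charged)

| time / h | target / % | electrophile / % |
|---|---|---|
| 1.50 | 4.6 | 95.2 |
| 3.00 | 9.9 | 91.0 |
| 5.00 | 13.1 | 86.9 |
| 6.00 | 14.9 | 84.1 |
| 8.00 | 19.8 | 78.8 |
| 10.0 | 24.5 | 76.8 |
| 12.0 | 27.9 | 73.2 |

(standard deviation of a reading: 1 percentage point)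

- amount of target in percent of the electrophile charged, at 3.0 h, 10 h and 30 h

- the earlier runs were read with a standard deviation of 1 percentage point

Start with one acid set free and ask whether the free base can take it. The base charge equals 30.0% of the electrophile charged, and Monday's target reads 27.9% at 12.0 h. At one acid per target, the base's room therefore ends 2.1 points beyond that reading.

So ask next what happens if the nucleophile takes the acid instead. My own reckoning takes this dearer price from the start: each target binds one nucleophile and its acid takes another, so [nucleophile] falls by two for each [target] gained.

Now ask how fast the flask goes at that price. Integrate rate = k[electrophile][nucleophile] with this loss of nucleophile, and put in Monday's last reading. This gives 0.0146 /M/h, the price-two constant: the second-order rate constant read from Monday's flask when each target costs two nucleophiles. It carries the scatter of that reading. Carried to 30 h, it gives 45.1% of target.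

The forecast says 9%, 23.5% and 46%, ending slightly above my figure. Its ground for the late course is: “the acid released probably protonates the nucleophile”.

The flask gives 8.91%, 23.5% and 44.1%.

    electrophile + nucleophile → acid set free + target (k = 2.26 × 10⁻⁴ /M/min)
    nucleophile + acid set free ⇌ protonated nucleophile, settled at all times (K = 230 /M)
    acid set free + free base ⇌ salt of the base (K = 808 /M, k = 0.0123 /M/min)
    electrophile + acid set free → side product (k = 1.02 × 10⁻⁴ /M/min)
    acid set free → by-product carried off (k = 0.0102 /min)

At 30.0 h this flask holds 95.9% of its free base, and protonated nucleophile equals 92.5% of the target formed. The price-two constant times the nucleophile left gives a pseudo-first-order constant of 0.0126 /h, against 0.0362 /h at the start. Take the parking of nucleophile with acid set free out of this flask, and target at 30.0 h reads 52.9% in place of 44.1%; that parking is one part of the missing target, together with the limited time. At price one the same constant reckons 55.2%, against that run's 52.9%.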